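(The data stem from a simulated flask for substances that don't exist.)

**Easy sum.** I began by adding G and J in the theta run, since on the suspected steps each Q taken stands as one of these two: Q and L share D, giving G and Z, and Z then turns G into J or falls to X.

| flask | Q | L | D | remark | time |
|---|---|---|---|---|---|
| theta | 1 mM | 2 mM | 1.5 mM | run made earlier |  |
| alpha | 1 mM | 1 mM | 1.5 mM | run made earlier |  |
| epsilon | 1 mM | 1.5 mM | 1.5 mM | run made earlier |  |
| south | 1.0 mM | 2.00 mM (fed, over 4.80 min) | 1.50 mM | all but L at the start; L goes in evenly over 4.80 min, the run ends at 6.0 min | 6.0 min |
| north | 1.0 mM | 2.00 mM | 1.50 mM | a single well-mixed tank run continuously and read at steady state, 6.0 min in it on average |  |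
| south-east | 1.0 mM | 2.00 mM | 1.50 mM | a closed flask charged with all of it at once and left for 6.0 min | 6.0 min |
| north-east | 1.0 mM | 2.00 mM | 1.50 mM | a tube with plug flow, the mixed feed as stated, residence time 6.0 min | 6.0 min |

| run | time / min | G / % | J / % |
|---|---|---|---|
| theta | 0.833 | 29.6 | 1.9 |
| theta | 2.00 | 35.1 | 6.7 |
| theta | 2.50 | 34.9 | 8.7 |
| theta | 4.00 | 30.5 | 13.1 |
| alpha | 0.667 | 30.5 | 1.2 |
| alpha | 1.50 | 46.5 | 4.5 |
| alpha | 3.00 | 51.8 | 8.9 |
| alpha | 5.00 | 52.5 | 11.0 |
| epsilon | 0.417 | 24.3 | 0.1 |
| epsilon | 0.833 | 32.3 | 3.0 |
| epsilon | 2.00 | 40.8 | 5.5 |
| epsilon | 5.00 | 40.1 | 15.8 |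

(scatter of a reading: 1 percentage point)

- the stated concentrations are those of everything mixed, before any reaction; amounts are the same in each set-up
- on the list of suspects stand: Q + D -> G; D + L -> Z; G + Z -> J; Z -> X
- the feed brings no volume worth counting
- the earlier runs were made in a closed, stirred flask

* the set-up with the highest amount of G at the outlet or at the end, in percent of the Q put in ("none" if the first two lie within 2 percentage points) (south / north / south-east / north-east / none)
* amount of G at the outlet or at the end, in percent of the Q put in, south
* amount of G at the outlet or at the end, in percent of the Q put in, north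
* amount of G at the outlet or at the end, in percent of the Q put in, south-east
* amount of G at the outlet or at the end, in percent of the Q put in, north-east

**Split number.** The sum read 43.6% at 2.50 min and 43.6% at 4.00 min, so I read that stall as marking D the limiting reagent. The L taken is then the D charge less the Q taken, which leaves 56.4% of Q beside a fraction 0.468 of L. The ratio of their logarithms is the selectivity factor s, here a reading of 0.754. Multiplied by Q over L as they stand, it gives the split number: D going to Q per D going to L.

**One number.** For theta's charge the split is 0.377, and Q's share of the D charge would take 41.1% of Q. For alpha the same sum gives 0.754 and 64.5%, against 63.5% read. So the number places G plus J, but it is silent on J, which I took from the readings, 13.1% in theta and rising. The closed flask and the tube should therefore end below 30.5% of G, and I set the tank near them.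

**Feeding L.** In south, L present stays under what has gone in, which averages half the charge over the feed. With that half charge of L and Q held at its full charge, my rough estimate of the split is 0.754, which is no lower limit, since Q falls as the run goes on; it takes 64.5% of Q and leaves G near 51.4%.

**Forecast.** The forecast, holding that “Feeding L slowly keeps L low while D is plentiful”, gave 61% for south, above mine, with 31% for north, 28% for south-east, 28% for north-east, and south best.

**Result.** The flasks gave 60.6% in south, 29.7% in north, 29.8% in south-east and 29.8% in north-east, so south came first.

    Q + D → G (k = 9.23 M⁻¹ s⁻¹)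
    D + L → Z (k = 11.3 M⁻¹ s⁻¹)
    G + Z → J (k = 3.62 M⁻¹ s⁻¹)
    Z → X (k = 0.00552 s⁻¹)

**Split again.** At 6.00 min in south, Q at 23% and L at 64% of its charge make s times Q over L 0.137, and the rate of D with Q over that with L stands at 0.15, with 77.0% of Q taken against my 64.5%. In the neighbouring fed flask with 2.5 mM of Q, the same half-charge reckoning gives a split of 1.89 and 39.2% of Q taken, and that flask holds 50.3% taken, with G at 46.5%.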